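**Retrosynthetic overview**
- The target comes from its tri-O-benzyl ether by neutral hydrogenolysis in the last step.
- The tetrahydrofuran ring is formed second, by reductive etherification of an α-aroyl lactone that carries a cis CH2OTBS group. Hydride enters the cis-fused oxocarbenium ion on its convex face, which sets C6 and C6a and puts the catechol-derived aryl endo.
- The C6a–C6 bond comes from Claisen C-acylation of the lactone enolate with the aroyl chloride.
- The lactone ring is formed first, together with the key C3–C3a bond. A chiral-NHC homoenolate of a γ-silyloxy enal (nucleophilic β-carbon) attacks the aldehyde carbon of benzyl-protected syringaldehyde. This joins two normally electrophilic carbons, gives the cis-4,5-disubstituted γ-butyrolactone and fixes the absolute configuration.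

Assumption: the (5aS,10bR) precatalyst is taken to give the (4S,5S) lactone; if it gives the mirror image, the equally available (5aR,10bS) salt is used and nothing else changes.
Assumption: benzyl-protected syringaldehyde, TBS-protected (E)-4-hydroxybut-2-enal and 3,4-bis(benzyloxy)benzoic acid are bought as catalogue building blocks.

**Step 1**
Reactants: 1 4-(benzyloxy)-3,5-dimethoxybenzaldehyde; 2 (E)-4-[(tert-butyldimethylsilyl)oxy]but-2-enal
Product: 3 (4S,5S)-5-[4-(benzyloxy)-3,5-dimethoxyphenyl]-4-({[tert-butyl(dimethyl)silyl]oxy}methyl)oxolan-2-one (cis lactone)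
Conditions: (5aS,10bR)-2-mesityl-5a,10b-dihydro-4H,6H-indeno[2,1-b][1,2,4]triazolo[4,3-d][1,4]oxazin-2-ium chloride (10 mol %), DBU (10 mol %), Ti(OiPr)4 (20 mol %), CH2Cl2, 23 °C; 2 added over 6 h to 1 (1.5 equiv)
Reagents that add atoms: none
Why: Proposed new method: the N-mesityl triazolylidene adds to enal 2 to give a Breslow intermediate whose β-carbon (homoenolate, reversed polarity) attacks the Ti-activated aldehyde 1 through a compact Ti-bridged transition state that places the aryl and CH2OTBS groups cis (C4 and C5 set together, facial sense from the aminoindanol backbone), and the alkoxide then closes onto the acyl azolium to release the lactone with no by-product; the closest known reactions are the cis-selective NHC homoenolate annulation of enals with aryl aldehydes to γ-butyrolactones and its Ti(OiPr)4-cooperative enantioselective enal–enal variant, whereas a γ-silyloxy enal and high ee with a simple aryl aldehyde are unproven.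

**Step 2**
Reactants: 3 (4S,5S)-5-[4-(benzyloxy)-3,5-dimethoxyphenyl]-4-({[tert-butyl(dimethyl)silyl]oxy}methyl)oxolan-2-one; 4 3,4-bis(benzyloxy)benzoic acid
Product: 6 (3RS,4S,5S)-3-[3,4-bis(benzyloxy)benzoyl]-5-[4-(benzyloxy)-3,5-dimethoxyphenyl]-4-({[tert-butyl(dimethyl)silyl]oxy}methyl)oxolan-2-one, via 3,4-bis(benzyloxy)benzoyl chloride 5 (not isolated)
Conditions: 4, (COCl)2, DMF (cat.), CH2Cl2, 23 °C, evaporate from toluene; 3, LiN(SiMe3)2 (2.2 equiv), THF, −78 °C; then 5, −78 to −30 °C; cold 1 M HCl quench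
Reagents that add atoms: none
Why: Claisen-type C-acylation of the lithium lactone enolate by the acid chloride made in the flask, driven by deprotonation of the β-keto lactone product by the second equivalent of the hindered amide base (as in the standard LiN(SiMe3)2 synthesis of β-keto esters from acid chlorides); C4 and C5 are untouched and the new α-centre is left as an epimer mixture because it equilibrates in step 3.

**Step 3**
Reactants: 6 (3RS,4S,5S)-3-[3,4-bis(benzyloxy)benzoyl]-5-[4-(benzyloxy)-3,5-dimethoxyphenyl]-4-({[tert-butyl(dimethyl)silyl]oxy}methyl)oxolan-2-one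
Product: 8 (3S,3aS,6S,6aR)-6-[3,4-bis(benzyloxy)phenyl]-3-[4-(benzyloxy)-3,5-dimethoxyphenyl]tetrahydro-1H,3H-furo[3,4-c]furan-1-one, via bicyclic oxocarbenium bromide 7 (not isolated)
Conditions: Et3SiH (3 equiv), BiBr3 (10 mol %, added last), MeCN, 0 °C; NaHCO3 quench at 0 °C
Reagents that add atoms: none
Why: Intramolecular reductive etherification of a silyloxy ketone: the α-epimers equilibrate through the enol, only the epimer with the aroyl group cis to CH2OTBS can close, and the cis-fused oxocarbenium ion 7 takes hydride on its convex face (the concave face is blocked by the lactone ring and its endo aryl), so the new H-6 and H-6a are cis to H-3a and the bis(benzyloxy)phenyl group ends up endo.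

**Step 4**
Reactants: 8 (3S,3aS,6S,6aR)-6-[3,4-bis(benzyloxy)phenyl]-3-[4-(benzyloxy)-3,5-dimethoxyphenyl]tetrahydro-1H,3H-furo[3,4-c]furan-1-one
Product: 9 (3S,3aS,6S,6aR)-6-(3,4-dihydroxyphenyl)-3-(4-hydroxy-3,5-dimethoxyphenyl)tetrahydro-1H,3H-furo[3,4-c]furan-1-one
Conditions: H2 (1 atm), 5% Pd/C, EtOAc, 23 °C, stopped at 3 equiv uptake
Reagents that add atoms: none
Why: Catalytic hydrogenolysis of the three aryl benzyl ethers under neutral conditions, which should be faster than cleavage of the hindered ring benzylic C–O bonds and avoids the acid or base that would epimerise the endo aryl groups through benzylic cations or quinone methides; no stereocentre is touched.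

**Compound list**
1 | 4-(benzyloxy)-3,5-dimethoxybenzaldehyde | COc1cc(C=O)cc(OC)c1OCc1ccccc1 | starting material
2 | (E)-4-[(tert-butyldimethylsilyl)oxy]but-2-enal | CC(C)(C)[Si](C)(C)OC/C=C/C=O | starting material
3 | (4S,5S)-5-[4-(benzyloxy)-3,5-dimethoxyphenyl]-4-({[tert-butyl(dimethyl)silyl]oxy}methyl)oxolan-2-one | COc1cc([C@H]2OC(=O)C[C@H]2CO[Si](C)(C)C(C)(C)C)cc(OC)c1OCc1ccccc1 | intermediate
4 | 3,4-bis(benzyloxy)benzoic acid | OC(=O)c1ccc(OCc2ccccc2)c(OCc2ccccc2)c1 | starting material
5 | 3,4-bis(benzyloxy)benzoyl chloride | ClC(=O)c1ccc(OCc2ccccc2)c(OCc2ccccc2)c1 | intermediate (not isolated)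
6 | (3RS,4S,5S)-3-[3,4-bis(benzyloxy)benzoyl]-5-[4-(benzyloxy)-3,5-dimethoxyphenyl]-4-({[tert-butyl(dimethyl)silyl]oxy}methyl)oxolan-2-one (α-carbon epimer mixture, left undefined in the SMILES) | COc1cc([C@H]2OC(=O)C(C(=O)c3ccc(OCc4ccccc4)c(OCc4ccccc4)c3)[C@H]2CO[Si](C)(C)C(C)(C)C)cc(OC)c1OCc1ccccc1 | intermediate
7 | (3S,3aS,6aR)-6-[3,4-bis(benzyloxy)phenyl]-3-[4-(benzyloxy)-3,5-dimethoxyphenyl]-1-oxo-3,3a,4,6a-tetrahydro-1H-furo[3,4-c]furan-5-ium bromide (cis-fused oxocarbenium ion) | COc1cc([C@H]2OC(=O)[C@@H]3[C@H]2C[O+]=C3c2ccc(OCc4ccccc4)c(OCc4ccccc4)c2)cc(OC)c1OCc1ccccc1.[Br-] | intermediate (not isolated)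
8 | (3S,3aS,6S,6aR)-6-[3,4-bis(benzyloxy)phenyl]-3-[4-(benzyloxy)-3,5-dimethoxyphenyl]tetrahydro-1H,3H-furo[3,4-c]furan-1-one (all four ring hydrogens cis, both aryl groups endo) | COc1cc([C@H]2OC(=O)[C@@H]3[C@H]2CO[C@@H]3c2ccc(OCc4ccccc4)c(OCc4ccccc4)c2)cc(OC)c1OCc1ccccc1 | intermediate
9 | (3S,3aS,6S,6aR)-6-(3,4-dihydroxyphenyl)-3-(4-hydroxy-3,5-dimethoxyphenyl)tetrahydro-1H,3H-furo[3,4-c]furan-1-one | COc1cc([C@H]2OC(=O)[C@@H]3[C@H]2CO[C@@H]3c2ccc(O)c(O)c2)cc(OC)c1O | target

**Step count and risks**
Total step count: 4. Longest linear sequence: 4 steps (1 and 2 to 3, then 6, 8 and 9).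

The three steps most likely to fail:

Step 1. The risks are enal self-annulation and benzoin formation, β-elimination of silanolate from the homoenolate, and modest cis selectivity or ee with this aldehyde. The fallback sets out from 1 and comes back to the route at 3, and builds the same two stereocentres with normal-polarity auxiliary chemistry. An Evans-type Mg-catalysed anti-aldol of 1 with (S)-4-benzyl-3-(pent-4-enoyl)oxazolidin-2-one (MgCl2, Et3N, Me3SiCl, EtOAc, then acidic methanol) is used. The aldehyde adds to the chelated Z-enolate on the face away from the benzyl group and gives (S)-4-benzyl-3-{(2R,3S)-3-[4-(benzyloxy)-3,5-dimethoxyphenyl]-3-hydroxy-2-(prop-2-en-1-yl)propanoyl}oxazolidin-2-one F1. LiBH4 in wet THF removes the auxiliary to give (1S,2S)-1-[4-(benzyloxy)-3,5-dimethoxyphenyl]-2-(prop-2-en-1-yl)propane-1,3-diol F2. TBSCl and imidazole silylate only the primary hydroxyl to give (1S,2S)-1-[4-(benzyloxy)-3,5-dimethoxyphenyl]-2-({[tert-butyl(dimethyl)silyl]oxy}methyl)pent-4-en-1-ol F3. Ozonolysis (O3, CH2Cl2/MeOH, −78 °C, then Me2S) gives the lactol (4S,5S)-5-[4-(benzyloxy)-3,5-dimethoxyphenyl]-4-({[tert-butyl(dimethyl)silyl]oxy}methyl)oxolan-2-ol F4. Oxidation with PhI(OAc)2 and catalytic TEMPO then gives 3.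

Step 3. The risks are reduction of the aryl ketone before ring closure, loss of the acidic α-proton to a stable push–pull enol ether, and acid-induced epimerisation of the endo aryl ether to the exo isomer. The fallback sets out from 6 and comes back at 8, and separates ring closure from reduction. Desilylation of 6 with HF·pyridine in THF gives the isolable ring-closed hemiketal (3S,3aS,6aR)-6-[3,4-bis(benzyloxy)phenyl]-3-[4-(benzyloxy)-3,5-dimethoxyphenyl]-6-hydroxytetrahydro-1H,3H-furo[3,4-c]furan-1-one F5. This is then reduced with Et3SiH and BF3·OEt2 in CH2Cl2 at −78 °C, where the lactol ionises and is trapped on the convex face before the ketone or the product can react.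

Step 4. The risk is hydrogenolysis of the ring benzylic C–O bonds (the lactone C3–O and the ether C6–O), which would open the bicycle. The fallback sets out from 8 and comes back at 9. It replaces hydrogenolysis by Lewis-acid dealkylation with BCl3 and pentamethylbenzene as cation scavenger in CH2Cl2 at −78 °C. This fallback makes no new compound (F0).

**Further compounds**
F1 | step 1 | (S)-4-benzyl-3-{(2R,3S)-3-[4-(benzyloxy)-3,5-dimethoxyphenyl]-3-hydroxy-2-(prop-2-en-1-yl)propanoyl}oxazolidin-2-one | COc1cc([C@@H](O)[C@@H](CC=C)C(=O)N2[C@@H](Cc3ccccc3)COC2=O)cc(OC)c1OCc1ccccc1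
F2 | step 1 | (1S,2S)-1-[4-(benzyloxy)-3,5-dimethoxyphenyl]-2-(prop-2-en-1-yl)propane-1,3-diol | COc1cc([C@@H](O)[C@@H](CC=C)CO)cc(OC)c1OCc1ccccc1
F3 | step 1 | (1S,2S)-1-[4-(benzyloxy)-3,5-dimethoxyphenyl]-2-({[tert-butyl(dimethyl)silyl]oxy}methyl)pent-4-en-1-ol | COc1cc([C@@H](O)[C@@H](CC=C)CO[Si](C)(C)C(C)(C)C)cc(OC)c1OCc1ccccc1
F4 | step 1 | (4S,5S)-5-[4-(benzyloxy)-3,5-dimethoxyphenyl]-4-({[tert-butyl(dimethyl)silyl]oxy}methyl)oxolan-2-ol (anomer mixture) | COc1cc([C@H]2OC(O)C[C@H]2CO[Si](C)(C)C(C)(C)C)cc(OC)c1OCc1ccccc1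
F5 | step 3 | (3S,3aS,6aR)-6-[3,4-bis(benzyloxy)phenyl]-3-[4-(benzyloxy)-3,5-dimethoxyphenyl]-6-hydroxytetrahydro-1H,3H-furo[3,4-c]furan-1-one (anomer mixture) | COc1cc([C@H]2OC(=O)[C@@H]3[C@H]2COC3(O)c2ccc(OCc4ccccc4)c(OCc4ccccc4)c2)cc(OC)c1OCc1ccccc1
F0 | step 4 | none | none
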